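**Plan**
- Retrosynthesis: the two benzyl ethers (on the 8-OH and 3'-OH) are removed last. Ring C is then cut at O1–C8a (copper-catalysed aryl ether closure) and at C2–C3 (Claisen condensation), giving a ring A bromoacetophenone and a ring B benzoate.
- Ring A is cut at C4a–C5 and C8–C8a. It carries, in sequence, C4a (acyl), C5–H, C6–OMe, C7–OMe, C8–OH and C8a–O1. C5–C8 with their oxygens map onto 3,4-dimethoxyfuran (its ring oxygen becomes the 8-OH), and C4a/C8a map onto an alkyne bearing an acetyl group and a bromine.
- Forward order: the furan is made from dimethyl diglycolate and dimethyl oxalate; ring A arises by cycloaddition and aromatisation; ring B is bought as the benzoate; the two are joined as a 1,3-diketone; ring C is closed last.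
- Stereochemistry: the target has no stereocentre, so none has to be set.

Key step: step 6

Remark: the oxanorbornadiene formed in the key step is racemic and transient, and the 1,3-diketone is drawn in its diketo form although it should exist largely as the chelated enol.

**Step 1**
Reactants: 1 dimethyl diglycolate (dimethyl 2,2'-oxydiacetate); 2 dimethyl oxalate
Product: 3 dimethyl 3,4-dihydroxyfuran-2,5-dicarboxylate
Conditions: NaOMe (2.2 equiv), MeOH, reflux; then aq. HCl, 0 °C
Reagents that add atoms: none
Why: A double Claisen (Hinsberg-type) condensation in which each α-methylene of the diglycolate acylates one oxalate carbonyl should close the five-membered ring, driven by precipitation of the disodium enediolate, which aromatises to the dihydroxyfuran on acidification.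

**Step 2**
Reactants: 3 dimethyl 3,4-dihydroxyfuran-2,5-dicarboxylate
Product: 4 dimethyl 3,4-dimethoxyfuran-2,5-dicarboxylate
Conditions: Me2SO4, K2CO3, acetone, reflux
Reagents that add atoms: dimethyl sulfate, COS(=O)(=O)OC
Why: The two enolic hydroxyls are acidic (vinylogous carbonic acids) and should undergo Williamson-type O-methylation cleanly under carbonate conditions.

**Step 3**
Reactants: 4 dimethyl 3,4-dimethoxyfuran-2,5-dicarboxylate
Product: 5 3,4-dimethoxyfuran-2,5-dicarboxylic acid
Conditions: NaOH, H2O/MeOH, reflux; then aq. HCl to pH 1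
Reagents that add atoms: sodium hydroxide, [Na+].[OH-]
Why: Saponification of the two unhindered methyl esters should give the diacid, which precipitates on acidification.

**Step 4**
Reactants: 5 3,4-dimethoxyfuran-2,5-dicarboxylic acid
Product: 6 3,4-dimethoxyfuran
Conditions: Cu powder (cat.), quinoline, 200–220 °C, product distilled out under N2
Reagents that add atoms: none
Why: Copper-promoted thermal protodecarboxylation of furan-2-carboxylic acids is the established way to free the α-positions, and distilling the volatile furan out of the basic medium protects it from acid and heat.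

**Step 5**
Reactants: 7 but-3-yn-2-one
Product: 8 4-bromobut-3-yn-2-one
Conditions: NBS (1.1 equiv), AgNO3 (10 mol %), acetone, rt, dark
Reagents that add atoms: N-bromosuccinimide, O=C1CCC(=O)N1Br
Why: Silver-catalysed electrophilic bromination of the terminal alkyne via a silver acetylide should give the 1-bromoalkyne without touching the ketone; the product is used promptly as a solution.

**Step 6**
Reactants: 6 3,4-dimethoxyfuran; 8 4-bromobut-3-yn-2-one (1.2 equiv)
Product: 10 1-(2-bromo-3-hydroxy-4,5-dimethoxyphenyl)ethanone, via oxanorbornadiene cycloadduct 9 (not isolated)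
Conditions: toluene, 25–60 °C, dark; then CF3CO2H (0.2 equiv), 0 °C to rt
Reagents that add atoms: none
Why: The electron-rich diene 6 and the acceptor alkyne 8 should combine in a concerted suprafacial [4+2] cycloaddition that forms C4a–C5 and C8–C8a (flavone numbering) and closes the six-membered carbocycle of ring A as the 2-acetyl-3-bromo-7-oxanorbornadiene 9; CF3CO2H then protonates the bridging oxygen, the C5–O bond breaks, and loss of the C8 proton aromatises the ring to phenol 10. The closest known reactions are the Diels–Alder additions of furans to 3-bromopropiolates and bromoalkynyl ketones and the acid-catalysed isomerisation of 7-oxanorbornadienes to phenols. The only ring made is closed by intermolecular cycloaddition, both new σ-bonds forming in one event rather than by cyclisation of a chain. The two bridgehead stereocentres of 9 are held cis by the oxygen bridge, arise as a racemate and are erased on aromatisation, so no stereocontrol is required. The furan is symmetrical, so the cycloaddition has no regiochemical issue and the selectivity needed is the direction of bridge opening: cleavage at the bridgehead next to the acetyl-bearing carbon gives a pentadienyl cation with charge on C5, on methoxy-bearing C7 and on bromine-bearing C8a, whereas the other cleavage would put charge on C4a beside the ketone, so the hydroxyl should stay on C8 next to the bromine.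

**Step 7**
Reactants: 10 1-(2-bromo-3-hydroxy-4,5-dimethoxyphenyl)ethanone
Product: 11 1-[3-(benzyloxy)-2-bromo-4,5-dimethoxyphenyl]ethanone
Conditions: BnBr, K2CO3, DMF, rt to 50 °C
Reagents that add atoms: benzyl bromide, BrCc1ccccc1
Why: Williamson etherification of the phenoxide should mask the 8-hydroxyl before strong base and copper are used; carbonate is too weak to enolise the aryl methyl ketone.

**Step 8**
Reactants: 12 methyl 3-hydroxy-4,5-dimethoxybenzoate
Product: 13 methyl 3-(benzyloxy)-4,5-dimethoxybenzoate
Conditions: BnBr, K2CO3, DMF, 60 °C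
Reagents that add atoms: benzyl bromide, BrCc1ccccc1
Why: Williamson etherification of the only free phenol gives the ring B acyl donor carrying the same protecting group as ring A, so both can be removed together at the end.

**Step 9**
Reactants: 11 1-[3-(benzyloxy)-2-bromo-4,5-dimethoxyphenyl]ethanone; 13 methyl 3-(benzyloxy)-4,5-dimethoxybenzoate
Product: 14 1-[3-(benzyloxy)-2-bromo-4,5-dimethoxyphenyl]-3-[3-(benzyloxy)-4,5-dimethoxyphenyl]propane-1,3-dione
Conditions: NaH (2.5 equiv), THF, 0 °C to reflux; then aq. HCl, 0 °C
Reagents that add atoms: none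
Why: In this crossed Claisen condensation only ketone 11 can enolise and ester 13 has no α-hydrogen, and irreversible deprotonation of the 1,3-diketone formed should pull the equilibrium to product, forming the C2–C3 bond.

**Step 10**
Reactants: 14 1-[3-(benzyloxy)-2-bromo-4,5-dimethoxyphenyl]-3-[3-(benzyloxy)-4,5-dimethoxyphenyl]propane-1,3-dione
Product: 15 8-(benzyloxy)-2-[3-(benzyloxy)-4,5-dimethoxyphenyl]-6,7-dimethoxy-4H-chromen-4-one
Conditions: CuI (10 mol %), 1,10-phenanthroline (20 mol %), K2CO3 (2 equiv), DMF, 110 °C, N2
Reagents that add atoms: none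
Why: Intramolecular Ullmann-type C–O coupling of the diketonate oxygen with the ortho aryl bromide, known for 1-(2-bromoaryl)-1,3-diketones, should close the six-membered pyranone (O1–C8a); C-arylation would require a four-membered ring and cannot compete.

**Step 11**
Reactants: 15 8-(benzyloxy)-2-[3-(benzyloxy)-4,5-dimethoxyphenyl]-6,7-dimethoxy-4H-chromen-4-one
Product: 16 8-hydroxy-2-(3-hydroxy-4,5-dimethoxyphenyl)-6,7-dimethoxy-4H-chromen-4-one (target)
Conditions: H2 (1 atm), 10% Pd/C, EtOAc/MeOH, rt, stopped at full conversion
Reagents that add atoms: none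
Why: Catalytic hydrogenolysis should cleave both benzyl aryl ethers while the methyl ethers and the C2–C3 double bond of the chromone (a vinylogous ester conjugated to two arenes) survive at atmospheric pressure.

**Compound list**
1 | dimethyl diglycolate (dimethyl 2,2'-oxydiacetate) | COC(=O)COCC(=O)OC | starting material
2 | dimethyl oxalate | COC(=O)C(=O)OC | starting material
3 | dimethyl 3,4-dihydroxyfuran-2,5-dicarboxylate | COC(=O)c1oc(C(=O)OC)c(O)c1O | intermediate
4 | dimethyl 3,4-dimethoxyfuran-2,5-dicarboxylate | COC(=O)c1oc(C(=O)OC)c(OC)c1OC | intermediate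
5 | 3,4-dimethoxyfuran-2,5-dicarboxylic acid | COc1c(C(=O)O)oc(C(=O)O)c1OC | intermediate
6 | 3,4-dimethoxyfuran | COc1cocc1OC | intermediate
7 | but-3-yn-2-one | CC(=O)C#C | starting material
8 | 4-bromobut-3-yn-2-one | CC(=O)C#CBr | intermediate
9 | 1-(3-bromo-5,6-dimethoxy-7-oxabicyclo[2.2.1]hepta-2,5-dien-2-yl)ethanone (racemic, one enantiomer drawn) | CC(=O)C1=C(Br)[C@H]2O[C@@H]1C(OC)=C2OC | intermediate
10 | 1-(2-bromo-3-hydroxy-4,5-dimethoxyphenyl)ethanone | CC(=O)c1cc(OC)c(OC)c(O)c1Br | intermediate
11 | 1-[3-(benzyloxy)-2-bromo-4,5-dimethoxyphenyl]ethanone | CC(=O)c1cc(OC)c(OC)c(OCc2ccccc2)c1Br | intermediate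
12 | methyl 3-hydroxy-4,5-dimethoxybenzoate | COC(=O)c1cc(O)c(OC)c(OC)c1 | starting material
13 | methyl 3-(benzyloxy)-4,5-dimethoxybenzoate | COC(=O)c1cc(OCc2ccccc2)c(OC)c(OC)c1 | intermediate
14 | 1-[3-(benzyloxy)-2-bromo-4,5-dimethoxyphenyl]-3-[3-(benzyloxy)-4,5-dimethoxyphenyl]propane-1,3-dione | O=C(CC(=O)c1cc(OCc2ccccc2)c(OC)c(OC)c1)c1cc(OC)c(OC)c(OCc2ccccc2)c1Br | intermediate
15 | 8-(benzyloxy)-2-[3-(benzyloxy)-4,5-dimethoxyphenyl]-6,7-dimethoxy-4H-chromen-4-one | COc1cc(-c2cc(=O)c3cc(OC)c(OC)c(OCc4ccccc4)c3o2)cc(OCc2ccccc2)c1OC | intermediate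
16 | 8-hydroxy-2-(3-hydroxy-4,5-dimethoxyphenyl)-6,7-dimethoxy-4H-chromen-4-one | COc1cc(-c2cc(=O)c3cc(OC)c(OC)c(O)c3o2)cc(O)c1OC | target

**Step count**
Total: 11 steps. Longest linear sequence: 9 steps (steps 1, 2, 3, 4, 6, 7, 9, 10, 11).

**Steps most likely to fail**

Step 6. The furan may react as a carbon nucleophile instead of a diene (conjugate addition to the bromoalkynone with loss of bromide, or oligomerisation), or the oxygen bridge may open in the unwanted direction. The fallback builds the same ring A ketone by arene substitution and sets out from 12. Bromination ortho to the free phenol (NBS, cat. iPr2NH, CH2Cl2, 0 °C; the position is also para to the 5-methoxy group) should give methyl 2-bromo-3-hydroxy-4,5-dimethoxybenzoate F1. Benzylation (BnBr, K2CO3, DMF) gives methyl 3-(benzyloxy)-2-bromo-4,5-dimethoxybenzoate F2. Aminolysis with MeNH(OMe)·HCl and AlMe3 in CH2Cl2 gives the Weinreb amide 3-(benzyloxy)-2-bromo-N,4,5-trimethoxy-N-methylbenzamide F3. Addition of MeMgBr in THF at 0 °C stops at the ketone, and the route is rejoined at 11.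

Step 10. Insertion of copper into the electron-rich C8a–Br bond, which has substituents on both ortho positions, may be slow, so that protodebromination or base-induced retro-Claisen cleavage of the diketone takes over. The fallback forms the C8a–O bond first and closes ring C at O1–C2 by condensation; it sets out from 11. Palladium-catalysed hydroxylation of the aryl bromide (Pd2(dba)3, tBuXPhos, KOH, dioxane/H2O, 100 °C) should give 1-[3-(benzyloxy)-2-hydroxy-4,5-dimethoxyphenyl]ethanone F4. Claisen condensation of its dianion with ester 13 (NaH, THF, reflux) gives 1-[3-(benzyloxy)-2-hydroxy-4,5-dimethoxyphenyl]-3-[3-(benzyloxy)-4,5-dimethoxyphenyl]propane-1,3-dione F5. Acid-catalysed cyclodehydration (cat. TsOH·H2O, toluene, reflux) then returns to the route at 15.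

Step 9. The equilibrium condensation may stall because the trioxygenated benzoate is a poor electrophile, leaving the ketone enolate to undergo self-aldol condensation. The fallback replaces the reversible ester condensation by irreversible acylation of a preformed enolate; it sets out from 13. Saponification (LiOH, THF/H2O) gives 3-(benzyloxy)-4,5-dimethoxybenzoic acid F6, and (COCl)2 with cat. DMF in CH2Cl2 gives 3-(benzyloxy)-4,5-dimethoxybenzoyl chloride F7. The lithium enolate of 11 (LiN(SiMe3)2, 2.2 equiv, THF, −78 °C) is then acylated with F7, and the route is rejoined at 14.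

**Further compounds**
F1 | step 6 | methyl 2-bromo-3-hydroxy-4,5-dimethoxybenzoate | COC(=O)c1cc(OC)c(OC)c(O)c1Br
F2 | step 6 | methyl 3-(benzyloxy)-2-bromo-4,5-dimethoxybenzoate | COC(=O)c1cc(OC)c(OC)c(OCc2ccccc2)c1Br
F3 | step 6 | 3-(benzyloxy)-2-bromo-N,4,5-trimethoxy-N-methylbenzamide | CON(C)C(=O)c1cc(OC)c(OC)c(OCc2ccccc2)c1Br
F4 | step 10 | 1-[3-(benzyloxy)-2-hydroxy-4,5-dimethoxyphenyl]ethanone | CC(=O)c1cc(OC)c(OC)c(OCc2ccccc2)c1O
F5 | step 10 | 1-[3-(benzyloxy)-2-hydroxy-4,5-dimethoxyphenyl]-3-[3-(benzyloxy)-4,5-dimethoxyphenyl]propane-1,3-dione | O=C(CC(=O)c1cc(OCc2ccccc2)c(OC)c(OC)c1)c1cc(OC)c(OC)c(OCc2ccccc2)c1O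
F6 | step 9 | 3-(benzyloxy)-4,5-dimethoxybenzoic acid | OC(=O)c1cc(OCc2ccccc2)c(OC)c(OC)c1
F7 | step 9 | 3-(benzyloxy)-4,5-dimethoxybenzoyl chloride | ClC(=O)c1cc(OCc2ccccc2)c(OC)c(OC)c1
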